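## Analysis of the target

The target 21 is a flavonol: a benzo ring (ring A) fused to a 4-pyranone (ring C), with a 3,4-dihydroxyphenyl group (ring B) on C2 and a hydroxyl on C3. It has no stereocentre, so the problem is one of constitution and of telling six oxygen substituents apart. Ring A is fully substituted: C4a carries the C4 carbonyl, C5 a hydroxyl, C6, C7 and C8 methoxy groups, and C8a the ring oxygen O1. The catechol, the 3-hydroxy-4-pyranone enol and the electron-rich ring A oxidise easily in base and air, and the three methyl ethers must survive the release of four hydroxyls, which rules out a final Lewis-acid ether cleavage. The hard part is this hexasubstituted ring A, in which the C5 oxygen must be distinguished from the three methoxy oxygens and from O1. Two features make this tractable. First, the oxygens on C5 and C8a are the two ortho neighbours of C4a, and the methoxy groups lie symmetrically behind them, so ring A can come from a 2,6-dioxygenated 3,4,5-trimethoxybenzoyl unit with a mirror plane through C4a and C7, which a single benzylation desymmetrises. Second, C2 is bonded to O1 and to ring B and so stands at the oxidation level of a carboxylic ester, whereas C3 is the alpha carbon of the C4 ketone; the C2=C3 bond is therefore what an acyl ylide leaves behind after olefinating an aryl ester.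

## Retrosynthetic reasoning

21 ⇒ 20. The three O–CH2Ph bonds at C5, C3' and C4' are cut first. Benzyl ethers are chosen because neutral hydrogenolysis frees all three hydroxyls at once and leaves the methyl ethers alone. The benzyl group on the C5 oxygen is also what distinguishes it from the methoxy oxygens throughout the route.

20 ⇒ 17. The C3–O bond is cut back to C3–H. The carbon that becomes C3 is the ylide carbon of the key step, and an oxygen on it would demand a less nucleophilic alpha-alkoxy acyl ylide. In the flavone 17, the C3–H between C2 and the C4 carbonyl is the most acidic C–H, so the forward step is deprotonation, borylation and peroxide oxidation.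

17 ⇒ 16. The C2=C3 bond is cut by a Wittig transform. C2 becomes the carbonyl carbon of an aryl ester whose phenolic oxygen is O1, and C3 becomes the carbon of an acyl ylide on the neighbouring ring position. This cut is preferred because the O1–C8a and C4–C4a bonds then already sit in a simple benzoyl derivative, and ring B enters as a plain aroyl group. The closure is thermal and neutral, with no free ortho phenol and no oxidant. The forward step must make the stabilised ylide olefinate an ester carbonyl held in a six-membered arrangement.

16 ⇒ 12 and 13. The C3–C4 bond is cut next. The acyl group is the carboxyl of acid 12, activated as the acid chloride 14. The one-carbon ylide 15 comes from the phosphonium salt 13. The forward step must acylate 15 at the acid chloride while leaving the aryl ester untouched.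

12 ⇒ 11. The carboxyl is taken back to an aldehyde. A free acid would be alkylated before the phenols and would interfere with the aroylation, and an ester protecting group would have to be cleaved next to an aryl ester. The aldehyde is inert in both earlier steps and is oxidised only when the acid is needed.

11 ⇒ 8 and 9. The ester C–O bond, the future O1–C2 bond, is cut. It gives the phenol 8 and the ring B acid 9, which is activated as its chloride 10.

8 ⇒ 6 and 7. The benzyl ether is cut. The two hydroxyls of 6 are equivalent, so monoalkylation with 7 gives one constitution whichever oxygen reacts. The forward step must stop after one alkylation.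

6 ⇒ 4. The bond from the formyl carbon (the future C4) to the ring (the future C4a) is cut. The diol 4 has a single unsubstituted ring carbon, ortho to both hydroxyls, so the formylation has no regiochemical choice.

4 ⇒ 2 ⇒ 1. The two C–O bonds of the diol are traced through C–B to C–Br bonds and back to the parent arene 1. Its two equivalent positions, each ortho to one outer methoxy group and para to the other, are the natural sites of electrophilic bromination. Everything stays symmetric until the benzylation.

## Alternatives that were turned down

Alternative 1: Ring A is disconnected instead of ring C, at the C4a–C5 bond, and traced to a squarate-derived cyclobutenone A2 that carries the finished pyranone with ring B and a benzyloxy group on the future C3.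
- Key step: heating A2 should open the four-membered ring to a vinylketene, whose ketene carbon closes onto the pyranone C–H carbon in a six-electron electrocyclisation. Tautomerisation would give the flavone A1 with a free 5-OH.
- For: the three methoxy groups arrive in fixed order from the cyclobutenone carbons, the C5 hydroxyl is born unprotected and unambiguous, and the C3 oxygen is present from the start. A1 is one hydrogenolysis from the target, and on these points this route is stronger than the chosen one.
- Against: A2 needs a 4-pyranone metalated next to its ring oxygen and added 1,2 to a cyclobutenedione carbonyl, although the pyranone is itself a Michael acceptor and has a second acidic position. The tertiary alkoxide must then be methylated. The electrocyclisation must also engage an electron-poor, cross-conjugated pyranone double bond.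
- Comparison: the risk is spread over precursor assembly and key step alike. The chosen strategy reaches its precursor by standard aromatic chemistry and keeps the risk in one thermal step.

Alternative 2: Three bonds of ring C are cut at once (O1–C8a, C4–C4a and O1–C2), leading to the symmetric aryne A5, released from the silyl triflate A4, and the arylpropiolic acid A6.
- Key step: fluoride would generate A5, the carboxylate of A6 would add, the aryl anion would attack the acyl carbon, and the freed phenoxide would add 6-endo to the ynone to give the tetramethoxyflavone A3.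
- For: this is the most convergent plan, and the symmetry of A5 removes any regiochemical question in the insertion. On convergence it beats the chosen route.
- Against: A4 is itself a hexasubstituted arene that needs a multistep synthesis. Protonation of the aryl anion (simple O-arylation) competes with the acyl shift, and 5-exo closure of the ynone would give an aurone. A3 has four methyl ethers and no C3 oxygen, so a selective 5-O-demethylation with a boron or aluminium halide, which also endangers the benzyl ethers, and a C3 hydroxylation would still be needed.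
- Comparison: the chosen strategy marks the C5 oxygen with a benzyl group from the outset and needs only one post-cyclisation functionalisation.

Alternative 3: Ring C is cut at O1–C8a and closed by copper-catalysed intramolecular O-arylation of the enolate of the 1,3-diketone A8, whose aroyl ring carries two equivalent ortho bromides.
- Key step: the enolate oxygen displaces one bromide to give the 5-bromoflavone A7, which already carries the C3 benzyloxy group.
- For: the C3 oxygen is built in, the two bromides are equivalent, and this type of ring closure is well established. On the C3 oxygen it is stronger than the chosen route.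
- Against: the second bromide in A7 must still be exchanged for hydroxyl at the most hindered position of the molecule, between the peri carbonyl and the C6 methoxy group, under basic conditions that threaten the pyranone. A8 must be made by C-acylation with a doubly ortho-substituted benzoyl electrophile, where O-acylation competes.
- Comparison: the chosen route places every ring A oxygen early, on an unhindered arene, and leaves no carbon–halogen bond to be converted late.

Key step: step 8

## Route

Remark: the target is achiral and is numbered as a flavone (O1, C2, C3, C4, C4a, C5 to C8, C8a, primed positions on ring B); compounds 1, 7, 9 and 13 are taken to be commercial.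

Step 1
Reactants: 1 1,2,3-trimethoxybenzene
Product: 2 1,5-dibromo-2,3,4-trimethoxybenzene
Conditions: NBS (2.1 equiv), MeCN, 0 °C → rt
Reagents that add atoms: N-bromosuccinimide, O=C1CCC(=O)N1Br
Why: Electrophilic aromatic bromination; C4 and C6 of 1 are each ortho to one outer methoxy group and para to the other, whereas C5 is activated only by the twisted central methoxy group, so two equivalents of NBS should stop at the 4,6-dibromide 2.

Step 2
Reactants: 2 1,5-dibromo-2,3,4-trimethoxybenzene
Product: 4 4,5,6-trimethoxybenzene-1,3-diol, via bis(pinacolboronate) 3 (not isolated)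
Conditions: B2pin2 (2.6 equiv), Pd(dppf)Cl2 (5 mol %), KOAc, 1,4-dioxane, 90 °C; then THF, aq NaOH, 30 % H2O2, 0 °C; cold acidic work-up under N2
Reagents that add atoms: hydrogen peroxide, OO (both hydroxyl oxygens); bis(pinacolato)diboron, CC1(C)OB(OC1(C)C)B1OC(C)(C)C(C)(C)O1 (boryl groups of intermediate 3 only)
Why: Miyaura borylation of both aryl bromides, then oxidation of the C–B bonds by alkaline peroxide through a 1,2-aryl shift from boron to oxygen; each bromide has a free ortho position, so oxidative addition is not hindered. The diol is acidified cold and kept under nitrogen because the electron-rich resorcinolate is air-sensitive.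

Step 3
Reactants: 4 4,5,6-trimethoxybenzene-1,3-diol
Product: 6 2,6-dihydroxy-3,4,5-trimethoxybenzaldehyde, via chloro(methoxy)methyl arene 5 (not isolated)
Conditions: Cl2CHOMe (1.2 equiv), TiCl4 (2.5 equiv), CH2Cl2, −10 → 0 °C; then 1 M HCl, 0 °C → rt
Reagents that add atoms: dichloromethyl methyl ether, COC(Cl)Cl (formyl carbon); water, O (carbonyl oxygen)
Why: Rieche formylation; the titanium phenoxide delivers the electrophile to the ortho carbon, and the only unsubstituted ring carbon of 4 is ortho to both hydroxyls, so no regiochemical choice exists. Aqueous acid hydrolyses the racemic chloro ether 5 to the aldehyde, whose carbonyl deactivates the ring against further substitution.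

Step 4
Reactants: 6 2,6-dihydroxy-3,4,5-trimethoxybenzaldehyde; 7 benzyl bromide
Product: 8 2-(benzyloxy)-6-hydroxy-3,4,5-trimethoxybenzaldehyde
Conditions: BnBr (1.0 equiv), K2CO3 (1.1 equiv), acetone, rt → 40 °C
Reagents that add atoms: none
Why: Williamson ether synthesis; the two hydroxyls of 6 are equivalent, so either gives 8, and after the first alkylation the remaining hydroxyl is locked in a hydrogen bond to the aldehyde oxygen and should react much more slowly.

Step 5
Reactants: 8 2-(benzyloxy)-6-hydroxy-3,4,5-trimethoxybenzaldehyde; 9 3,4-bis(benzyloxy)benzoic acid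
Product: 11 3-(benzyloxy)-2-formyl-4,5,6-trimethoxyphenyl 3,4-bis(benzyloxy)benzoate, via 3,4-bis(benzyloxy)benzoyl chloride 10 (not isolated)
Conditions: 9, (COCl)2, DMF (cat.), CH2Cl2, 0 °C → rt, evaporate; then 8, Et3N, DMAP (cat.), CH2Cl2, 0 °C → rt
Reagents that add atoms: oxalyl chloride, O=C(Cl)C(=O)Cl (chlorine of intermediate 10 only)
Why: Acid chloride formation followed by DMAP-catalysed O-acylation; the acylpyridinium intermediate is reactive enough for the hindered, hydrogen-bonded phenol of 8, and the aldehyde is inert.

Step 6
Reactants: 11 3-(benzyloxy)-2-formyl-4,5,6-trimethoxyphenyl 3,4-bis(benzyloxy)benzoate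
Product: 12 2-(benzyloxy)-6-{[3,4-bis(benzyloxy)benzoyl]oxy}-3,4,5-trimethoxybenzoic acid
Conditions: NaClO2, NaH2PO4, 2-methyl-2-butene, t-BuOH/THF/H2O, 0 °C → rt
Reagents that add atoms: sodium chlorite, [Na+].[O-]Cl=O
Why: Pinnick oxidation; chlorous acid adds to the aldehyde and fragments to the acid, the alkene traps the hypochlorous acid, and the buffered medium leaves the aryl ester and benzyl ethers alone. Ring A has neither a free position nor a free phenol, so ring chlorination is not expected.

Step 7
Reactants: 12 2-(benzyloxy)-6-{[3,4-bis(benzyloxy)benzoyl]oxy}-3,4,5-trimethoxybenzoic acid; 13 methyltriphenylphosphonium bromide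
Product: 16 3-(benzyloxy)-4,5,6-trimethoxy-2-[(triphenyl-λ5-phosphanylidene)acetyl]phenyl 3,4-bis(benzyloxy)benzoate, via acid chloride 14 (not isolated), via methylenetriphenylphosphorane 15 (not isolated)
Conditions: 12, (COCl)2, DMF (cat.), CH2Cl2, 0 °C → rt, evaporate; 13 (2.05 equiv), NaN(SiMe3)2 (2.0 equiv), THF, 0 °C; then 14 in THF added at −78 °C, → 0 °C
Reagents that add atoms: oxalyl chloride, O=C(Cl)C(=O)Cl (chlorine of intermediate 14 only)
Why: Acylation of a non-stabilised ylide by an acid chloride with transylidation in the flask: one equivalent of 15 is acylated to the acylphosphonium salt and the second deprotonates it to the stabilised ylide 16. At −78 °C the acid chloride should react far faster than the aryl ester, and the slight excess of 13 over the amide base ensures that no free amide is left to attack the ester.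

Step 8
Reactants: 16 3-(benzyloxy)-4,5,6-trimethoxy-2-[(triphenyl-λ5-phosphanylidene)acetyl]phenyl 3,4-bis(benzyloxy)benzoate
Product: 17 5-(benzyloxy)-2-[3,4-bis(benzyloxy)phenyl]-6,7,8-trimethoxy-4H-chromen-4-one
Conditions: toluene, 110 °C, N2
Reagents that add atoms: none
Why: Intramolecular Wittig olefination of an ester carbonyl: the ylide carbon of 16 (future C3) adds to the aryl ester carbonyl (future C2), the betaine closes to an oxaphosphetane, and cycloreversion expels Ph3PO to leave the C2=C3 bond. The closest known reaction type is the thermal cyclisation of (2-acyloxybenzoyl)methylene phosphoranes to chromones and flavones. Ring C closes by a 6-exo-trig addition of carbon to the ester C=O, and the ester oxygen stays in the ring as O1. No stereocentre is formed. The step needs olefination to win over mere transfer of the aroyl group to carbon; both start from the same tetrahedral adduct, and the diacyl ylide with a free phenoxide that acyl transfer would give can add back through O1 to that adduct, so both channels should end at 17. The only other oxygen ortho to the acyl ylide is a benzyl ether, so no second ester competes and no free phenol is exposed to aurone-type closure. The two ortho substituents twist the acyl ylide out of the plane of ring A and hold its carbon over the ester carbonyl, which should offset the low electrophilicity of the 3,4-dialkoxybenzoate.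

Step 9
Reactants: 17 5-(benzyloxy)-2-[3,4-bis(benzyloxy)phenyl]-6,7,8-trimethoxy-4H-chromen-4-one
Product: 20 5-(benzyloxy)-2-[3,4-bis(benzyloxy)phenyl]-3-hydroxy-6,7,8-trimethoxy-4H-chromen-4-one, via 3-lithioflavone 18 (not isolated), via flavon-3-yl dimethyl boronate 19 (not isolated)
Conditions: LiN(iPr)2 (1.3 equiv), THF, −78 °C; B(OMe)3, −78 → 0 °C; AcOH, 30 % H2O2, 0 °C → rt
Reagents that add atoms: hydrogen peroxide, OO (C3 oxygen); trimethyl borate, COB(OC)OC (boron of intermediate 19 only)
Why: Deprotonation of the flavone at C3, the vinylic C–H between C2 and the C4 carbonyl, then trapping with the borate ester and oxidative 1,2-shift from boron to oxygen under buffered peroxide. All hydroxyls are masked as ethers, so no acidic proton competes.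

Step 10
Reactants: 20 5-(benzyloxy)-2-[3,4-bis(benzyloxy)phenyl]-3-hydroxy-6,7,8-trimethoxy-4H-chromen-4-one
Product: 21 2-(3,4-dihydroxyphenyl)-3,5-dihydroxy-6,7,8-trimethoxy-4H-chromen-4-one (3,5,3',4'-tetrahydroxy-6,7,8-trimethoxyflavone)
Conditions: H2 (1 atm), 10 % Pd/C, THF/MeOH, rt
Reagents that add atoms: none
Why: Hydrogenolysis of the three aryl benzyl ethers under neutral conditions; the methyl ethers are inert, and the reaction is stopped after uptake of three equivalents of hydrogen so that the C2=C3 bond is not reduced. The product is handled under inert gas because the catechol and the enol are air-sensitive.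

## Compound list

1 | 1,2,3-trimethoxybenzene | COc1cccc(OC)c1OC | starting material
2 | 1,5-dibromo-2,3,4-trimethoxybenzene | COc1c(Br)cc(Br)c(OC)c1OC | intermediate
3 | 2,2'-(4,5,6-trimethoxy-1,3-phenylene)bis(4,4,5,5-tetramethyl-1,3,2-dioxaborolane) | COc1c(B2OC(C)(C)C(C)(C)O2)cc(B2OC(C)(C)C(C)(C)O2)c(OC)c1OC | intermediate
4 | 4,5,6-trimethoxybenzene-1,3-diol | COc1c(O)cc(O)c(OC)c1OC | intermediate
5 | 2-[chloro(methoxy)methyl]-4,5,6-trimethoxybenzene-1,3-diol (racemic, present as its titanium phenoxide) | COC(Cl)c1c(O)c(OC)c(OC)c(OC)c1O | intermediate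
6 | 2,6-dihydroxy-3,4,5-trimethoxybenzaldehyde | COc1c(O)c(C=O)c(O)c(OC)c1OC | intermediate
7 | benzyl bromide | BrCc1ccccc1 | starting material
8 | 2-(benzyloxy)-6-hydroxy-3,4,5-trimethoxybenzaldehyde | COc1c(O)c(C=O)c(OCc2ccccc2)c(OC)c1OC | intermediate
9 | 3,4-bis(benzyloxy)benzoic acid | O=C(O)c1ccc(OCc2ccccc2)c(OCc2ccccc2)c1 | starting material
10 | 3,4-bis(benzyloxy)benzoyl chloride | O=C(Cl)c1ccc(OCc2ccccc2)c(OCc2ccccc2)c1 | intermediate
11 | 3-(benzyloxy)-2-formyl-4,5,6-trimethoxyphenyl 3,4-bis(benzyloxy)benzoate | COc1c(OC)c(OCc2ccccc2)c(C=O)c(OC(=O)c2ccc(OCc3ccccc3)c(OCc3ccccc3)c2)c1OC | intermediate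
12 | 2-(benzyloxy)-6-{[3,4-bis(benzyloxy)benzoyl]oxy}-3,4,5-trimethoxybenzoic acid | COc1c(OC)c(OCc2ccccc2)c(C(=O)O)c(OC(=O)c2ccc(OCc3ccccc3)c(OCc3ccccc3)c2)c1OC | intermediate
13 | methyltriphenylphosphonium bromide | C[P+](c1ccccc1)(c1ccccc1)c1ccccc1.[Br-] | starting material
14 | 3-(benzyloxy)-2-(chlorocarbonyl)-4,5,6-trimethoxyphenyl 3,4-bis(benzyloxy)benzoate | COc1c(OC)c(OCc2ccccc2)c(C(=O)Cl)c(OC(=O)c2ccc(OCc3ccccc3)c(OCc3ccccc3)c2)c1OC | intermediate
15 | methylenetriphenylphosphorane | C=P(c1ccccc1)(c1ccccc1)c1ccccc1 | intermediate
16 | 3-(benzyloxy)-4,5,6-trimethoxy-2-[(triphenyl-λ5-phosphanylidene)acetyl]phenyl 3,4-bis(benzyloxy)benzoate | COc1c(OC)c(OCc2ccccc2)c(C(=O)C=P(c2ccccc2)(c2ccccc2)c2ccccc2)c(OC(=O)c2ccc(OCc3ccccc3)c(OCc3ccccc3)c2)c1OC | intermediate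
17 | 5-(benzyloxy)-2-[3,4-bis(benzyloxy)phenyl]-6,7,8-trimethoxy-4H-chromen-4-one | COc1c(OC)c(OCc2ccccc2)c2c(=O)cc(-c3ccc(OCc4ccccc4)c(OCc4ccccc4)c3)oc2c1OC | intermediate
18 | {5-(benzyloxy)-2-[3,4-bis(benzyloxy)phenyl]-6,7,8-trimethoxy-4-oxo-4H-chromen-3-yl}lithium | COc1c(OC)c(OCc2ccccc2)c2c(=O)c([Li])c(-c3ccc(OCc4ccccc4)c(OCc4ccccc4)c3)oc2c1OC | intermediate
19 | dimethyl {5-(benzyloxy)-2-[3,4-bis(benzyloxy)phenyl]-6,7,8-trimethoxy-4-oxo-4H-chromen-3-yl}boronate | COB(OC)c1c(-c2ccc(OCc3ccccc3)c(OCc3ccccc3)c2)oc2c(OC)c(OC)c(OC)c(OCc3ccccc3)c2c1=O | intermediate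
20 | 5-(benzyloxy)-2-[3,4-bis(benzyloxy)phenyl]-3-hydroxy-6,7,8-trimethoxy-4H-chromen-4-one | COc1c(OC)c(OCc2ccccc2)c2c(=O)c(O)c(-c3ccc(OCc4ccccc4)c(OCc4ccccc4)c3)oc2c1OC | intermediate
21 | 2-(3,4-dihydroxyphenyl)-3,5-dihydroxy-6,7,8-trimethoxy-4H-chromen-4-one | COc1c(OC)c(O)c2c(=O)c(O)c(-c3ccc(O)c(O)c3)oc2c1OC | target

## Step count and least certain steps

Total step count: 10. Longest linear sequence: 10 steps (1 to 21; 7, 9 and 13 enter as purchased materials).

Step 8 (key step). The stabilised ylide may add too slowly to the electron-rich ester carbonyl. Alternatively the tetrahedral adduct may collapse by acyl transfer to carbon, and the doubly stabilised ylide so formed may lose the phosphine oxide only sluggishly, so that prolonged heating degrades material instead of closing the ring. Fallback, setting out from 16: the phosphorus is removed reductively with Zn/AcOH to give the methyl ketone 2-acetyl-3-(benzyloxy)-4,5,6-trimethoxyphenyl 3,4-bis(benzyloxy)benzoate F1. KOt-Bu in THF then effects a Baker–Venkataraman acyl shift to the diketone 1-[2-(benzyloxy)-6-hydroxy-3,4,5-trimethoxyphenyl]-3-[3,4-bis(benzyloxy)phenyl]propane-1,3-dione F2; the second ortho oxygen is a benzyl ether, so the aroyl group has only one destination. Acid-catalysed cyclodehydration (catalytic H2SO4 in AcOH, 60 °C) closes ring C through O1, and the route is rejoined at 17.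

Step 7. The non-stabilised ylide 15 may attack the aryl ester and strip the aroyl group, or 16 may be acylated a second time by 14 if the stoichiometry drifts. Fallback, setting out from 12 through 14: Me3SiCHN2 gives the diazoketone 3-(benzyloxy)-2-(diazoacetyl)-4,5,6-trimethoxyphenyl 3,4-bis(benzyloxy)benzoate F3. Aqueous HBr in Et2O at 0 °C converts it to the bromomethyl ketone 3-(benzyloxy)-2-(bromoacetyl)-4,5,6-trimethoxyphenyl 3,4-bis(benzyloxy)benzoate F4. PPh3 in toluene gives the salt {2-[2-(benzyloxy)-6-{[3,4-bis(benzyloxy)benzoyl]oxy}-3,4,5-trimethoxyphenyl]-2-oxoethyl}triphenylphosphonium bromide F5, and a wash with aqueous Na2CO3 deprotonates it, rejoining the route at 16. No strongly nucleophilic carbon base meets the aryl ester in this sequence.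

Step 9. Deprotonation may compete at the benzylic CH2 of the 5-O-benzyl group, which lies next to the lithium-binding C4 carbonyl, or borylation of the hindered C3 anion may be incomplete, returning 17. Fallback, setting out from 17: dimethyldioxirane in acetone/CH2Cl2 epoxidises the C2=C3 enol-ether bond to 2,3-epoxy-5,3',4'-tris(benzyloxy)-6,7,8-trimethoxyflavanone F6 (racemic). A trace of p-TsOH opens the epoxide at C2 to the oxocarbenium ion, which loses the C3 proton, rejoining the route at 20.

Step 2. The second borylation may be incomplete, or protodeborylation may leave mono-oxygenated material, and the diol may be oxidised by air during the alkaline peroxide work-up. Fallback, setting out from 2: copper-catalysed C–O coupling with benzyl alcohol (CuI, 3,4,7,8-tetramethyl-1,10-phenanthroline, Cs2CO3, toluene, 110 °C) gives 1,5-bis(benzyloxy)-2,3,4-trimethoxybenzene F7. Hydrogenolysis over Pd/C then frees the diol under neutral, reducing conditions, rejoining the route at 4.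

Step 3. TiCl4 may cleave a methyl ether next to a titanium phenoxide, or the very electron-rich diol may condense to diarylmethane-type material before formylation is complete. Fallback, setting out from 4: MOMCl and i-Pr2NEt protect both hydroxyls to give 2,3,4-trimethoxy-1,5-bis(methoxymethoxy)benzene F8. n-BuLi removes the proton between the two acetal oxygens (directed ortho-metalation) and DMF gives 3,4,5-trimethoxy-2,6-bis(methoxymethoxy)benzaldehyde F9. HCl in MeOH removes both acetals, rejoining the route at 6.

## Further compounds

F1 | step 8 | 2-acetyl-3-(benzyloxy)-4,5,6-trimethoxyphenyl 3,4-bis(benzyloxy)benzoate | COc1c(OC)c(OCc2ccccc2)c(C(C)=O)c(OC(=O)c2ccc(OCc3ccccc3)c(OCc3ccccc3)c2)c1OC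
F2 | step 8 | 1-[2-(benzyloxy)-6-hydroxy-3,4,5-trimethoxyphenyl]-3-[3,4-bis(benzyloxy)phenyl]propane-1,3-dione | COc1c(OC)c(OCc2ccccc2)c(C(=O)CC(=O)c2ccc(OCc3ccccc3)c(OCc3ccccc3)c2)c(O)c1OC
F3 | step 7 | 3-(benzyloxy)-2-(diazoacetyl)-4,5,6-trimethoxyphenyl 3,4-bis(benzyloxy)benzoate | COc1c(OC)c(OCc2ccccc2)c(C(=O)C=[N+]=[N-])c(OC(=O)c2ccc(OCc3ccccc3)c(OCc3ccccc3)c2)c1OC
F4 | step 7 | 3-(benzyloxy)-2-(bromoacetyl)-4,5,6-trimethoxyphenyl 3,4-bis(benzyloxy)benzoate | COc1c(OC)c(OCc2ccccc2)c(C(=O)CBr)c(OC(=O)c2ccc(OCc3ccccc3)c(OCc3ccccc3)c2)c1OC
F5 | step 7 | {2-[2-(benzyloxy)-6-{[3,4-bis(benzyloxy)benzoyl]oxy}-3,4,5-trimethoxyphenyl]-2-oxoethyl}triphenylphosphonium bromide | COc1c(OC)c(OCc2ccccc2)c(C(=O)C[P+](c2ccccc2)(c2ccccc2)c2ccccc2)c(OC(=O)c2ccc(OCc3ccccc3)c(OCc3ccccc3)c2)c1OC.[Br-]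
F6 | step 9 | 2,3-epoxy-5,3',4'-tris(benzyloxy)-6,7,8-trimethoxyflavanone (racemic, cis ring fusion, one enantiomer drawn) | COc1c(OC)c(OCc2ccccc2)c2C(=O)[C@@H]5O[C@]5(c3ccc(OCc4ccccc4)c(OCc4ccccc4)c3)Oc2c1OC
F7 | step 2 | 1,5-bis(benzyloxy)-2,3,4-trimethoxybenzene | COc1c(OCc2ccccc2)cc(OCc2ccccc2)c(OC)c1OC
F8 | step 3 | 2,3,4-trimethoxy-1,5-bis(methoxymethoxy)benzene | COCOc1cc(OCOC)c(OC)c(OC)c1OC
F9 | step 3 | 3,4,5-trimethoxy-2,6-bis(methoxymethoxy)benzaldehyde | COCOc1c(C=O)c(OCOC)c(OC)c(OC)c1OC
A1 | alternative 1 | 3-(benzyloxy)-2-[3,4-bis(benzyloxy)phenyl]-5-hydroxy-6,7,8-trimethoxy-4H-chromen-4-one | COc1c(OC)c(O)c2c(=O)c(OCc3ccccc3)c(-c3ccc(OCc4ccccc4)c(OCc4ccccc4)c3)oc2c1OC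
A2 | alternative 1 | 4-{5-(benzyloxy)-6-[3,4-bis(benzyloxy)phenyl]-4-oxo-4H-pyran-2-yl}-2,3,4-trimethoxycyclobut-2-en-1-one (racemic) | COC1=C(OC)C(OC)(c2cc(=O)c(OCc3ccccc3)c(-c3ccc(OCc4ccccc4)c(OCc4ccccc4)c3)o2)C1=O
A3 | alternative 2 | 2-[3,4-bis(benzyloxy)phenyl]-5,6,7,8-tetramethoxy-4H-chromen-4-one | COc1c(OC)c(OC)c2c(=O)cc(-c3ccc(OCc4ccccc4)c(OCc4ccccc4)c3)oc2c1OC
A4 | alternative 2 | 2,3,4,5-tetramethoxy-6-(trimethylsilyl)phenyl trifluoromethanesulfonate | COc1c(OC)c(OC)c([Si](C)(C)C)c(OS(=O)(=O)C(F)(F)F)c1OC
A5 | alternative 2 | 3,4,5,6-tetramethoxybenzyne | COC1=C(OC)C(OC)=C(OC)C#C1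
A6 | alternative 2 | 3-[3,4-bis(benzyloxy)phenyl]prop-2-ynoic acid | OC(=O)C#Cc1ccc(OCc2ccccc2)c(OCc2ccccc2)c1
A7 | alternative 3 | 3-(benzyloxy)-2-[3,4-bis(benzyloxy)phenyl]-5-bromo-6,7,8-trimethoxy-4H-chromen-4-one | COc1c(OC)c(Br)c2c(=O)c(OCc3ccccc3)c(-c3ccc(OCc4ccccc4)c(OCc4ccccc4)c3)oc2c1OC
A8 | alternative 3 | 2-(benzyloxy)-1-[3,4-bis(benzyloxy)phenyl]-3-(2,6-dibromo-3,4,5-trimethoxyphenyl)propane-1,3-dione (racemic, enolisable) | COc1c(OC)c(Br)c(C(=O)C(OCc2ccccc2)C(=O)c2ccc(OCc3ccccc3)c(OCc3ccccc3)c2)c(Br)c1OC
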